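## Retrosynthetic overview

- Last bond: C6–CH2, a Friedel–Crafts union of (2S)-8-(2-hydroxybenzyl)pinocembrin with the free tetrameric salicyl alcohol. C6 is then the only open carbon of ring A, so there is no 6/8 ambiguity.
- Key bond: O1–C2, an enantioselective 6-endo oxa-Michael closure of ring C on a 2'-hydroxychalcone whose 6'-oxygen is benzyl-blocked. This fixes which phenol closes (the benzyl group ends at C8) and sets (2S).
- Chalcone: from 2,4,6-trihydroxyacetophenone by 4,6-di-O-benzylation, C3 hydroxybenzylation with salicyl alcohol, and Claisen–Schmidt condensation with benzaldehyde.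
- Chain: three aryllithium-to-aldehyde additions (each fixes one ortho,para'-CH link), one global hydrogenolysis, one ester reduction.
- Ring order: all benzene rings are bought. Ring C is the only ring formed, after the 8-benzyl group is in place and before the chain is attached.

The facial sense of the new step-10 catalyst is not assigned in advance; experiment shows which enantiomer (from the corresponding tert-leucinol) is to be used.

Step-10 catalyst (made beforehand from the corresponding azide and P(4-MeOC6H4)3): 1-[3,5-bis(trifluoromethyl)phenyl]-3-[3,3-dimethyl-1-{[tris(4-methoxyphenyl)-λ5-phosphanylidene]amino}butan-2-yl]thiourea (stereochemistry not shown), SMILES COc1ccc(cc1)P(=NCC(NC(=S)Nc1cc(cc(c1)C(F)(F)F)C(F)(F)F)C(C)(C)C)(c1ccc(OC)cc1)c1ccc(OC)cc1.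

## Route

Step 1
Reactants: 1 methyl 5-formyl-2-hydroxybenzoate
Product: 2 methyl 2-(benzyloxy)-5-formylbenzoate
Conditions: BnBr (1.2 equiv), K2CO3, DMF, 60 °C
Reagents that add atoms: benzyl bromide, BrCc1ccccc1
Why: Williamson ether synthesis at the only acidic site; the benzyl ether keeps the aldehyde electrophilic for step 4 and is removed in the global hydrogenolysis of step 5.

Step 2
Reactants: 3 1-(benzyloxy)-2-bromobenzene; 4 4-(benzyloxy)-3-bromobenzaldehyde
Product: 6 [2-(benzyloxy)phenyl][4-(benzyloxy)-3-bromophenyl]methanol (racemic), via [2-(benzyloxy)phenyl]lithium 5 (not isolated)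
Conditions: n-BuLi (1.05 equiv), THF, −78 °C; then 4, −78 → −40 °C; H2O
Reagents that add atoms: none
Why: Bromine–lithium exchange followed by 1,2-addition of the aryllithium to the aldehyde (faster than exchange with the bromide of 4) fixes the link ortho to the outer oxygen and para to the inner one; the carbinol centre is erased in step 5.

Step 3
Reactants: 6 [2-(benzyloxy)phenyl][4-(benzyloxy)-3-bromophenyl]methanol; 4 4-(benzyloxy)-3-bromobenzaldehyde
Product: 8 {2-(benzyloxy)-5-[[2-(benzyloxy)phenyl](hydroxy)methyl]phenyl}[4-(benzyloxy)-3-bromophenyl]methanol (diastereomer mixture), via dilithiated carbinol 7 (not isolated)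
Conditions: n-BuLi (2.1 equiv), THF, −78 °C; then 4, −78 → −40 °C; H2O
Reagents that add atoms: none
Why: The first equivalent of n-BuLi makes the lithium alkoxide and the second performs bromine–lithium exchange ortho to the ether oxygen; aryllithium–aldehyde addition to a second molecule of 4 adds the next ring with its own bromide ready for the next cycle.

Step 4
Reactants: 8 {2-(benzyloxy)-5-[[2-(benzyloxy)phenyl](hydroxy)methyl]phenyl}[4-(benzyloxy)-3-bromophenyl]methanol; 2 methyl 2-(benzyloxy)-5-formylbenzoate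
Product: 10 methyl 2-(benzyloxy)-5-{[2-(benzyloxy)-5-{[2-(benzyloxy)-5-{[2-(benzyloxy)phenyl](hydroxy)methyl}phenyl](hydroxy)methyl}phenyl](hydroxy)methyl}benzoate (diastereomer mixture), via trilithiated diol 9 (not isolated)
Conditions: n-BuLi (3.1 equiv), THF, −78 °C; cannulated into 2 (1.1 equiv), THF, −78 °C; H2O
Reagents that add atoms: none
Why: Same exchange and aryllithium–aldehyde addition; inverse addition at −78 °C makes the aryllithium take the aldehyde of 2 chemoselectively over its methyl ester.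

Step 5
Reactants: 10 methyl 2-(benzyloxy)-5-{[2-(benzyloxy)-5-{[2-(benzyloxy)-5-{[2-(benzyloxy)phenyl](hydroxy)methyl}phenyl](hydroxy)methyl}phenyl](hydroxy)methyl}benzoate
Product: 11 methyl 2-hydroxy-5-{2-hydroxy-5-[2-hydroxy-5-(2-hydroxybenzyl)benzyl]benzyl}benzoate
Conditions: H2 (3 bar), Pd/C (10 wt %), EtOAc–MeOH, AcOH (cat.), rt
Reagents that add atoms: none
Why: Catalytic hydrogenolysis cleaves the four benzyl ethers and the three doubly benzylic, oxygen-activated carbinol C–O bonds in one operation, which removes all carbinol stereocentres while the ester and the diarylmethane links are inert.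

Step 6
Reactants: 11 methyl 2-hydroxy-5-{2-hydroxy-5-[2-hydroxy-5-(2-hydroxybenzyl)benzyl]benzyl}benzoate
Product: 12 2-(hydroxymethyl)-4-{2-hydroxy-5-[2-hydroxy-5-(2-hydroxybenzyl)benzyl]benzyl}phenol
Conditions: LiAlH4 (6 equiv), THF, 0 °C → rt; aq. potassium sodium tartrate
Reagents that add atoms: none
Why: Hydride reduction of the salicylate ester (the excess covers the four phenols) gives the saligenin-type alcohol; keeping it at or below room temperature avoids over-reduction of the o-hydroxybenzyl alcohol.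

Step 7
Reactants: 13 1-(2,4,6-trihydroxyphenyl)ethan-1-one
Product: 14 1-[2,4-bis(benzyloxy)-6-hydroxyphenyl]ethan-1-one
Conditions: BnBr (2.1 equiv), K2CO3, DMF, 0 °C → rt
Reagents that add atoms: benzyl bromide, BrCc1ccccc1
Why: Williamson etherification takes the 4-OH and one ortho-OH, while the last ortho-OH stays hydrogen-bonded to the acetyl group and unreactive; this differentiates the two ortho oxygens, which later decides which one closes ring C.

Step 8
Reactants: 14 1-[2,4-bis(benzyloxy)-6-hydroxyphenyl]ethan-1-one; 15 2-(hydroxymethyl)phenol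
Product: 17 1-[4,6-bis(benzyloxy)-2-hydroxy-3-(2-hydroxybenzyl)phenyl]ethan-1-one, via o-quinone methide 16 (not isolated)
Conditions: ZnCl2 (2 equiv), 1,4-dioxane, 80 °C, 14 in excess (1.5 equiv)
Reagents that add atoms: none
Why: Friedel–Crafts ortho-hydroxybenzylation through the zinc-bound o-quinone methide occurs at C3 next to the free phenol (the site where 2-hydroxy-4,6-dialkoxyacetophenones are halogenated) and not at C5, which is flanked by two benzyloxy groups.

Step 9
Reactants: 17 1-[4,6-bis(benzyloxy)-2-hydroxy-3-(2-hydroxybenzyl)phenyl]ethan-1-one; 18 benzaldehyde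
Product: 20 (E)-1-[4,6-bis(benzyloxy)-2-hydroxy-3-(2-hydroxybenzyl)phenyl]-3-phenylprop-2-en-1-one, via aldol adduct 19 (not isolated)
Conditions: KOH (50 % aq., 10 equiv), EtOH, rt, 36 h; cold 1 M HCl to pH 5
Reagents that add atoms: none
Why: Claisen–Schmidt condensation (aldol addition, then E1cB dehydration) of the methyl ketone gives the thermodynamic E-enone with the two phenoxides as spectators; any racemic flavanone formed is removed by chromatography.

Step 10
Reactants: 20 (E)-1-[4,6-bis(benzyloxy)-2-hydroxy-3-(2-hydroxybenzyl)phenyl]-3-phenylprop-2-en-1-one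
Product: 21 (2S)-5,7-bis(benzyloxy)-8-(2-hydroxybenzyl)-2-phenyl-2,3-dihydro-4H-chromen-4-one
Conditions: iminophosphorane–thiourea catalyst defined above (10 mol %, the enantiomer that gives the (2S)-flavanone), toluene (0.05 M), −20 °C, 24 h; then AcOH
Reagents that add atoms: none
Why: Proposed new method: an enantioselective 6-endo oxa-Michael cyclization of a non-activated 2'-hydroxychalcone under bifunctional iminophosphorane–thiourea catalysis, which closes ring C through the O1–C2 bond and sets C2; the superbasic P=N site deprotonates the chelated 2'-OH to a tight chiral phosphonium–phenoxide ion pair while the thiourea N–H pair binds the enone carbonyl, and the 6'-benzyloxy and 3'-benzyl groups twist the aroyl group out of plane so the O–H···O=C chelate is lost and the phenoxide can reach C-β; attack on the Si face of C-β gives (2S) and the enolate is protonated by the phosphonium N–H; kinetic control should hold because only the 2'-phenoxide can close (the 6'-oxygen is blocked), the equilibrium of 6'-alkoxy-2'-hydroxychalcones lies far on the flavanone side, and the remaining phenols buffer the base so that C3–H of the product is not deprotonated at −20 °C before the acid quench; the closest known reaction types are the amine–thiourea-catalysed oxa-Michael cyclization of chalcones activated by an α-ester group and iminophosphorane-catalysed conjugate additions to weakly electrophilic acceptors.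

Step 11
Reactants: 21 (2S)-5,7-bis(benzyloxy)-8-(2-hydroxybenzyl)-2-phenyl-2,3-dihydro-4H-chromen-4-one
Product: 22 (2S)-5,7-dihydroxy-8-(2-hydroxybenzyl)-2-phenyl-2,3-dihydro-4H-chromen-4-one
Conditions: H2 (1 atm), Pd/C (10 wt %), EtOAc–MeOH, rt, stopped after 2 equiv H2
Reagents that add atoms: none
Why: Hydrogenolysis of the two aryl benzyl ethers under neutral conditions leaves the ketone, the C2–O bond and the C2 configuration untouched.

Step 12
Reactants: 22 (2S)-5,7-dihydroxy-8-(2-hydroxybenzyl)-2-phenyl-2,3-dihydro-4H-chromen-4-one; 12 2-(hydroxymethyl)-4-{2-hydroxy-5-[2-hydroxy-5-(2-hydroxybenzyl)benzyl]benzyl}phenol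
Product: 24 sarmentosumin C, via chain o-quinone methide 23 (not isolated)
Conditions: ZnCl2 (3 equiv), 1,4-dioxane, 70 °C, 22 (1.5 equiv), slow addition of 12; reversed-phase HPLC
Reagents that add atoms: none
Why: ZnCl2-mediated Friedel–Crafts benzylation by the o-quinone methide of 12 goes to C6, the only unsubstituted carbon of the phloroglucinol ring and far more nucleophilic than any simple phenol ring of either partner; the non-basic medium does not open the 5-hydroxyflavanone, so (2S) is kept.

## Compound list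

1 | methyl 5-formyl-2-hydroxybenzoate | COC(=O)c1cc(C=O)ccc1O | starting material
2 | methyl 2-(benzyloxy)-5-formylbenzoate | COC(=O)c1cc(C=O)ccc1OCc1ccccc1 | intermediate
3 | 1-(benzyloxy)-2-bromobenzene | Brc1ccccc1OCc1ccccc1 | starting material
4 | 4-(benzyloxy)-3-bromobenzaldehyde | O=Cc1ccc(OCc2ccccc2)c(Br)c1 | starting material
5 | [2-(benzyloxy)phenyl]lithium | [Li]c1ccccc1OCc1ccccc1 | intermediate (not isolated)
6 | [2-(benzyloxy)phenyl][4-(benzyloxy)-3-bromophenyl]methanol (racemic) | OC(c1ccccc1OCc1ccccc1)c1ccc(OCc2ccccc2)c(Br)c1 | intermediate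
7 | lithium [2-(benzyloxy)phenyl][4-(benzyloxy)-3-lithiophenyl]methanolate | [Li]OC(c1ccccc1OCc1ccccc1)c1ccc(OCc2ccccc2)c([Li])c1 | intermediate (not isolated)
8 | {2-(benzyloxy)-5-[[2-(benzyloxy)phenyl](hydroxy)methyl]phenyl}[4-(benzyloxy)-3-bromophenyl]methanol (diastereomer mixture) | OC(c1ccccc1OCc1ccccc1)c1ccc(OCc2ccccc2)c(c1)C(O)c1ccc(OCc2ccccc2)c(Br)c1 | intermediate
9 | dilithium dialkoxide of 8 carrying C–Li in place of C–Br | [Li]OC(c1ccccc1OCc1ccccc1)c1ccc(OCc2ccccc2)c(c1)C(O[Li])c1ccc(OCc2ccccc2)c([Li])c1 | intermediate (not isolated)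
10 | methyl 2-(benzyloxy)-5-{[2-(benzyloxy)-5-{[2-(benzyloxy)-5-{[2-(benzyloxy)phenyl](hydroxy)methyl}phenyl](hydroxy)methyl}phenyl](hydroxy)methyl}benzoate (diastereomer mixture) | OC(c1ccccc1OCc1ccccc1)c1ccc(OCc2ccccc2)c(c1)C(O)c1ccc(OCc2ccccc2)c(c1)C(O)c1ccc(OCc2ccccc2)c(c1)C(=O)OC | intermediate
11 | methyl 2-hydroxy-5-{2-hydroxy-5-[2-hydroxy-5-(2-hydroxybenzyl)benzyl]benzyl}benzoate | COC(=O)c1cc(Cc2cc(Cc3cc(Cc4ccccc4O)ccc3O)ccc2O)ccc1O | intermediate
12 | 2-(hydroxymethyl)-4-{2-hydroxy-5-[2-hydroxy-5-(2-hydroxybenzyl)benzyl]benzyl}phenol | OCc1cc(Cc2cc(Cc3cc(Cc4ccccc4O)ccc3O)ccc2O)ccc1O | intermediate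
13 | 1-(2,4,6-trihydroxyphenyl)ethan-1-one | CC(=O)c1c(O)cc(O)cc1O | starting material
14 | 1-[2,4-bis(benzyloxy)-6-hydroxyphenyl]ethan-1-one | CC(=O)c1c(O)cc(OCc2ccccc2)cc1OCc1ccccc1 | intermediate
15 | 2-(hydroxymethyl)phenol | OCc1ccccc1O | starting material
16 | 6-methylidenecyclohexa-2,4-dien-1-one (o-quinone methide) | C=C1C=CC=CC1=O | intermediate (not isolated)
17 | 1-[4,6-bis(benzyloxy)-2-hydroxy-3-(2-hydroxybenzyl)phenyl]ethan-1-one | CC(=O)c1c(O)c(Cc2ccccc2O)c(OCc2ccccc2)cc1OCc1ccccc1 | intermediate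
18 | benzaldehyde | O=Cc1ccccc1 | starting material
19 | 1-[4,6-bis(benzyloxy)-2-hydroxy-3-(2-hydroxybenzyl)phenyl]-3-hydroxy-3-phenylpropan-1-one (racemic) | OC(CC(=O)c1c(O)c(Cc2ccccc2O)c(OCc2ccccc2)cc1OCc1ccccc1)c1ccccc1 | intermediate (not isolated)
20 | (E)-1-[4,6-bis(benzyloxy)-2-hydroxy-3-(2-hydroxybenzyl)phenyl]-3-phenylprop-2-en-1-one | O=C(/C=C/c1ccccc1)c1c(O)c(Cc2ccccc2O)c(OCc2ccccc2)cc1OCc1ccccc1 | intermediate
21 | (2S)-5,7-bis(benzyloxy)-8-(2-hydroxybenzyl)-2-phenyl-2,3-dihydro-4H-chromen-4-one | O=C1C[C@@H](c2ccccc2)Oc2c(Cc3ccccc3O)c(OCc3ccccc3)cc(OCc3ccccc3)c21 | intermediate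
22 | (2S)-5,7-dihydroxy-8-(2-hydroxybenzyl)-2-phenyl-2,3-dihydro-4H-chromen-4-one | O=C1C[C@@H](c2ccccc2)Oc2c(Cc3ccccc3O)c(O)cc(O)c21 | intermediate
23 | 4-{2-hydroxy-5-[2-hydroxy-5-(2-hydroxybenzyl)benzyl]benzyl}-6-methylidenecyclohexa-2,4-dien-1-one | C=C1C=C(Cc2cc(Cc3cc(Cc4ccccc4O)ccc3O)ccc2O)C=CC1=O | intermediate (not isolated)
24 | sarmentosumin C, (2S)-5,7-dihydroxy-8-(2-hydroxybenzyl)-6-{2-hydroxy-5-[2-hydroxy-5-[2-hydroxy-5-(2-hydroxybenzyl)benzyl]benzyl]benzyl}-2-phenyl-2,3-dihydro-4H-chromen-4-one | O=C1C[C@@H](c2ccccc2)Oc2c(Cc3ccccc3O)c(O)c(Cc3cc(Cc4cc(Cc5cc(Cc6ccccc6O)ccc5O)ccc4O)ccc3O)c(O)c21 | target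

## Step count and risks

Total step count: 12. Longest linear sequence: 6 (steps 2, 3, 4, 5, 6, 12, or equally steps 7, 8, 9, 10, 11, 12).

The three steps most likely to fail are steps 8, 10 and 12.

Step 8 may give some attack at C5, double benzylation, or loss of a benzyl ether under ZnCl2. The fallback replaces the Friedel–Crafts reaction by a regiospecific halogenation and cross-coupling. It sets out from 14: iodination with N-iodosuccinimide in DMF occurs ortho to the free phenol and gives 1-[4,6-bis(benzyloxy)-2-hydroxy-3-iodophenyl]ethan-1-one F1. Suzuki–Miyaura coupling of F1 with potassium [2-(benzyloxy)benzyl]trifluoroborate (PdCl2(dppf), K2CO3, THF–H2O, 80 °C) gives 1-{4,6-bis(benzyloxy)-3-[2-(benzyloxy)benzyl]-2-hydroxyphenyl}ethan-1-one F2. Condensation with 18 as in step 9 gives (E)-1-{4,6-bis(benzyloxy)-3-[2-(benzyloxy)benzyl]-2-hydroxyphenyl}-3-phenylprop-2-en-1-one F3, and cyclization as in step 10 gives (2S)-5,7-bis(benzyloxy)-8-[2-(benzyloxy)benzyl]-2-phenyl-2,3-dihydro-4H-chromen-4-one F4. Hydrogenolysis as in step 11 removes all three benzyl groups, and the fallback comes back to the route at 22.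

Step 10 is the new method; it may give low enantiomeric excess, slow turnover, or erosion through retro-oxa-Michael opening. The fallback uses known chemistry and sets out from 20: NaOAc in refluxing EtOH closes the ring without stereocontrol to give racemic 5,7-bis(benzyloxy)-8-(2-hydroxybenzyl)-2-phenyl-2,3-dihydro-4H-chromen-4-one F5. Preparative HPLC on an amylose tris(3,5-dimethylphenylcarbamate) phase delivers the (2S)-enantiomer, and the fallback comes back to the route at 21. The (2R)-enantiomer is re-equilibrated with NaOAc in EtOH (ring opening and reclosure) and recycled.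

Step 12 may suffer from self-condensation of the free polyphenolic alcohol 12, over-alkylation, or partial racemization under heating with ZnCl2. The fallback changes the electrophile from a free o-quinone methide precursor to a non-nucleophilic peracetate. It sets out from 12: Ac2O and pyridine give 2-(acetoxymethyl)-4-{2-acetoxy-5-[2-acetoxy-5-(2-acetoxybenzyl)benzyl]benzyl}phenyl acetate F6. Sc(OTf)3 (10 mol %) in nitromethane at room temperature ionises its benzylic acetate and alkylates C6 of 22, giving the tetra-O-acetate of sarmentosumin C F7 (acetylated on the four chain phenols). Acidic methanolysis (HCl in MeOH, rt), which does not endanger C2, removes the acetates, and the fallback comes back to the route at 24.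

## Further compounds

F1 | step 8 | 1-[4,6-bis(benzyloxy)-2-hydroxy-3-iodophenyl]ethan-1-one | CC(=O)c1c(O)c(I)c(OCc2ccccc2)cc1OCc1ccccc1
F2 | step 8 | 1-{4,6-bis(benzyloxy)-3-[2-(benzyloxy)benzyl]-2-hydroxyphenyl}ethan-1-one | CC(=O)c1c(O)c(Cc2ccccc2OCc2ccccc2)c(OCc2ccccc2)cc1OCc1ccccc1
F3 | step 8 | (E)-1-{4,6-bis(benzyloxy)-3-[2-(benzyloxy)benzyl]-2-hydroxyphenyl}-3-phenylprop-2-en-1-one | O=C(/C=C/c1ccccc1)c1c(O)c(Cc2ccccc2OCc2ccccc2)c(OCc2ccccc2)cc1OCc1ccccc1
F4 | step 8 | (2S)-5,7-bis(benzyloxy)-8-[2-(benzyloxy)benzyl]-2-phenyl-2,3-dihydro-4H-chromen-4-one | O=C1C[C@@H](c2ccccc2)Oc2c(Cc3ccccc3OCc3ccccc3)c(OCc3ccccc3)cc(OCc3ccccc3)c21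
F5 | step 10 | racemic 5,7-bis(benzyloxy)-8-(2-hydroxybenzyl)-2-phenyl-2,3-dihydro-4H-chromen-4-one | O=C1CC(c2ccccc2)Oc2c(Cc3ccccc3O)c(OCc3ccccc3)cc(OCc3ccccc3)c21
F6 | step 12 | 2-(acetoxymethyl)-4-{2-acetoxy-5-[2-acetoxy-5-(2-acetoxybenzyl)benzyl]benzyl}phenyl acetate | CC(=O)OCc1cc(Cc2cc(Cc3cc(Cc4ccccc4OC(C)=O)ccc3OC(C)=O)ccc2OC(C)=O)ccc1OC(C)=O
F7 | step 12 | sarmentosumin C tetra-O-acetate (four chain phenols acetylated) | O=C1C[C@@H](c2ccccc2)Oc2c(Cc3ccccc3O)c(O)c(Cc3cc(Cc4cc(Cc5cc(Cc6ccccc6OC(C)=O)ccc5OC(C)=O)ccc4OC(C)=O)ccc3OC(C)=O)c(O)c21
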